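**Retrosynthetic overview**
- Target 14 ⇐ MOM removal ⇐ aromatic Claisen shift of an O-(1,1-dimethylallyl) ether on the new B-ring hydroxyl: the C–O bond is made first and the O→C transposition then places the prenyl group next to the isoflavone.
- That hydroxyl and the pyran ring ⇐ one operation on a 4'-hydroxy-3'-prenyl isoflavone: aerobic Cu-catalysed ortho-oxygenation (aryl C–O) → o-quinone → o-quinone methide → oxa-6π closure (pyran C–O). This is the key step.
- The 3'-prenylphenol ⇐ Claisen shift of the 4'-O-(1,1-dimethylallyl) ether ⇐ Pd-catalysed O-allylation of 7-O-MOM-genistein ⇐ genistein.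
- Ring order: the chromone (A/C) and the B ring are bought intact in genistein; the only ring formed is the dimethylpyran, in step 5.

Assumption: the target has no stereocentre and no alkene that needs an E/Z descriptor, so it is achiral and no stereocontrol is required; the transient sp3 centres of the Claisen dienones are racemic and are erased on tautomerisation.
Assumption: the allyl carbonate 4 is not treated as a catalogue item and is made in step 2.

**Route**

Step 1
Reactants: 1 genistein
Product: 2 5-hydroxy-3-(4-hydroxyphenyl)-7-(methoxymethoxy)-4H-chromen-4-one (7-O-MOM-genistein)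
Conditions: MOMCl (1.05 equiv), K2CO3 (1.1 equiv), acetone, 0 °C → rt
Reagents that add atoms: chloromethyl methyl ether (MOMCl), COCCl
Why: O-alkylation (Williamson-type acetal formation) of the monoanion at the most acidic 7-OH (vinylogous acid, pKa about 7), while the 4'-OH (pKa about 10) and the chelated 5-OH stay free with one equivalent of weak base.

Step 2
Reactants: 3 2-methylbut-3-en-2-ol
Product: 4 tert-butyl (2-methylbut-3-en-2-yl) carbonate
Conditions: n-BuLi (1.05 equiv), THF, −78 → 0 °C; then Boc2O (1.1 equiv), 0 °C → rt; aqueous work-up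
Reagents that add atoms: di-tert-butyl dicarbonate (Boc2O), CC(C)(C)OC(=O)OC(=O)OC(C)(C)C
Why: acylation of the lithium tert-alkoxide with Boc2O is the standard preparation of tertiary allyl tert-butyl carbonates.

Step 3
Reactants: 2 7-O-MOM-genistein; 4 tert-butyl (2-methylbut-3-en-2-yl) carbonate
Product: 5 5-hydroxy-7-(methoxymethoxy)-3-{4-[(2-methylbut-3-en-2-yl)oxy]phenyl}-4H-chromen-4-one
Conditions: Pd(PPh3)4 (3 mol%), 4 (1.5 equiv), THF, 0 °C → rt
Reagents that add atoms: none
Why: decarboxylative Tsuji–Trost O-allylation, in which the 4'-phenoxide (the only non-chelated phenol) attacks the more substituted terminus of the 1,1-dimethyl-π-allyl-Pd cation to give the branched tertiary ether under kinetic control at low temperature.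

Step 4
Reactants: 5 the 4'-O-(1,1-dimethylallyl) ether
Product: 7 5-hydroxy-3-[4-hydroxy-3-(3-methylbut-2-en-1-yl)phenyl]-7-(methoxymethoxy)-4H-chromen-4-one (7-O-MOM-isowighteone), via ortho-dienone 6 (not isolated)
Conditions: N,N-diethylaniline, 130 °C, Ar
Reagents that add atoms: none
Why: aromatic [3,3] Claisen rearrangement of a tertiary allyl aryl ether delivers the linear prenyl group to the ortho carbon (both ortho positions are equivalent) and dienone 6 tautomerises to the phenol.

Step 5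
Reactants: 7 7-O-MOM-isowighteone
Product: 10 5-hydroxy-3-(8-hydroxy-2,2-dimethyl-2H-chromen-6-yl)-7-(methoxymethoxy)-4H-chromen-4-one (7-O-MOM-semilicoisoflavone B), via o-quinone 8 (not isolated), via o-quinone methide 9 (not isolated)
Conditions: [Cu(MeCN)4]PF6 (10 mol%), N,N'-di-tert-butylethylenediamine (DBED, 20 mol%), O2 (1 atm), 4 Å MS, CH2Cl2 (0.02 M, slow addition of 7), rt; then Ar purge, Et3N (2 equiv), 40 °C
Reagents that add atoms: dioxygen, O=O
Why: Proposed new method: a tyrosinase-like Cu2O2/DBED species should oxygenate the only free ortho position of the 4'-phenolate (new aryl C–O bond) to give o-quinone 8, whose prenyl CH2 is vinylogously acidified so that amine base tautomerises it to the (Z)-hydroxy-o-quinone methide 9, which closes by oxa-6π electrocyclisation onto the original phenol oxygen (pyran C–O bond) with re-aromatisation as the driving force, so the substrate dictates that the ring oxygen sits para and the new OH meta to the isoflavone; the closest known reaction types are the Cu/DBED-catalysed aerobic ortho-oxygenation of phenols to o-quinones and the base-induced isomerisation of prenyl-p-quinones to chromenols, which have not been merged or shown on o-prenylphenols.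

Step 6
Reactants: 10 7-O-MOM-semilicoisoflavone B; 4 tert-butyl (2-methylbut-3-en-2-yl) carbonate
Product: 11 3-{2,2-dimethyl-8-[(2-methylbut-3-en-2-yl)oxy]-2H-chromen-6-yl}-5-hydroxy-7-(methoxymethoxy)-4H-chromen-4-one
Conditions: Pd(PPh3)4 (3 mol%), 4 (1.5 equiv), THF, 0 °C → rt
Reagents that add atoms: none
Why: the same decarboxylative Tsuji–Trost O-allylation, now on the chromen-8-ol, the only phenol that is neither protected nor locked in the 5-OH/C4=O hydrogen bond.

Step 7
Reactants: 11 the chromen-8-yl 1,1-dimethylallyl ether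
Product: 13 5-hydroxy-3-[8-hydroxy-2,2-dimethyl-7-(3-methylbut-2-en-1-yl)-2H-chromen-6-yl]-7-(methoxymethoxy)-4H-chromen-4-one, via ortho-dienone 12 (not isolated)
Conditions: N,N-diethylaniline, 135 °C, Ar
Reagents that add atoms: none
Why: aromatic [3,3] Claisen rearrangement in which the regiochemistry is forced, because the only ortho carbon that carries hydrogen is C-7 (the other is C-8a with the ring oxygen), and dienone 12 re-aromatises to the phenol.

Step 8
Reactants: 13 the 7-O-MOM ether of the target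
Product: 14 5,7-dihydroxy-3-[8-hydroxy-2,2-dimethyl-7-(3-methylbut-2-en-1-yl)-2H-chromen-6-yl]-4H-chromen-4-one (target)
Conditions: 3 M aq. HCl/MeOH (1:4), 45 °C, 1–2 h
Reagents that add atoms: none
Why: acid-catalysed hydrolysis of the aryl MOM acetal under the dilute HCl/MeOH conditions routinely used as the last step for prenylated and pyrano-fused isoflavones, mild enough to leave the prenyl group and the chromene intact.

**Compound list**
1 | genistein (5,7-dihydroxy-3-(4-hydroxyphenyl)-4H-chromen-4-one) | O=c1c(-c2ccc(O)cc2)coc2cc(O)cc(O)c12 | starting material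
2 | 5-hydroxy-3-(4-hydroxyphenyl)-7-(methoxymethoxy)-4H-chromen-4-one | COCOc1cc(O)c2c(c1)occ(-c1ccc(O)cc1)c2=O | intermediate
3 | 2-methylbut-3-en-2-ol | C=CC(C)(C)O | starting material
4 | tert-butyl (2-methylbut-3-en-2-yl) carbonate | C=CC(C)(C)OC(=O)OC(C)(C)C | intermediate
5 | 5-hydroxy-7-(methoxymethoxy)-3-{4-[(2-methylbut-3-en-2-yl)oxy]phenyl}-4H-chromen-4-one | COCOc1cc(O)c2c(c1)occ(-c1ccc(OC(C)(C)C=C)cc1)c2=O | intermediate
6 | 4-[5-hydroxy-7-(methoxymethoxy)-4-oxo-4H-chromen-3-yl]-6-(3-methylbut-2-en-1-yl)cyclohexa-2,4-dien-1-one (racemic, transient) | COCOc1cc(O)c2c(c1)occ(C1=CC(CC=C(C)C)C(=O)C=C1)c2=O | intermediate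
7 | 5-hydroxy-3-[4-hydroxy-3-(3-methylbut-2-en-1-yl)phenyl]-7-(methoxymethoxy)-4H-chromen-4-one | COCOc1cc(O)c2c(c1)occ(-c1ccc(O)c(CC=C(C)C)c1)c2=O | intermediate
8 | 5-[5-hydroxy-7-(methoxymethoxy)-4-oxo-4H-chromen-3-yl]-3-(3-methylbut-2-en-1-yl)cyclohexa-3,5-diene-1,2-dione (transient) | COCOc1cc(O)c2c(c1)occ(C1=CC(=O)C(=O)C(CC=C(C)C)=C1)c2=O | intermediate
9 | (6Z)-2-hydroxy-4-[5-hydroxy-7-(methoxymethoxy)-4-oxo-4H-chromen-3-yl]-6-(3-methylbut-2-en-1-ylidene)cyclohexa-2,4-dien-1-one (transient) | COCOc1cc(O)c2c(c1)occ(C1=C/C(=C/C=C(C)C)C(=O)C(O)=C1)c2=O | intermediate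
10 | 5-hydroxy-3-(8-hydroxy-2,2-dimethyl-2H-chromen-6-yl)-7-(methoxymethoxy)-4H-chromen-4-one | COCOc1cc(O)c2c(c1)occ(-c1cc(O)c3OC(C)(C)C=Cc3c1)c2=O | intermediate
11 | 3-{2,2-dimethyl-8-[(2-methylbut-3-en-2-yl)oxy]-2H-chromen-6-yl}-5-hydroxy-7-(methoxymethoxy)-4H-chromen-4-one | COCOc1cc(O)c2c(c1)occ(-c1cc(OC(C)(C)C=C)c3OC(C)(C)C=Cc3c1)c2=O | intermediate
12 | 6-[5-hydroxy-7-(methoxymethoxy)-4-oxo-4H-chromen-3-yl]-2,2-dimethyl-7-(3-methylbut-2-en-1-yl)-2H-chromen-8(7H)-one (racemic, transient) | COCOc1cc(O)c2c(c1)occ(C1=CC3=C(OC(C)(C)C=C3)C(=O)C1CC=C(C)C)c2=O | intermediate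
13 | 5-hydroxy-3-[8-hydroxy-2,2-dimethyl-7-(3-methylbut-2-en-1-yl)-2H-chromen-6-yl]-7-(methoxymethoxy)-4H-chromen-4-one | COCOc1cc(O)c2c(c1)occ(-c1cc3C=CC(C)(C)Oc3c(O)c1CC=C(C)C)c2=O | intermediate
14 | 5,7-dihydroxy-3-[8-hydroxy-2,2-dimethyl-7-(3-methylbut-2-en-1-yl)-2H-chromen-6-yl]-4H-chromen-4-one (achiral) | CC(C)=CCc1c(-c2coc3cc(O)cc(O)c3c2=O)cc2c(c1O)OC(C)(C)C=C2 | target

**Step count and risks**
Total step count: 8 (steps 1–8, including the one-step preparation of reagent 4).
Longest linear sequence: 7 (genistein 1 → 14 through steps 1, 3, 4, 5, 6, 7 and 8).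

Step 5 (the proposed new cascade) is the most likely to fail. The o-quinone 8 may be intercepted by unreacted phenol 7, the product phenol 10 may be oxidised further, and the 5-OH/C4=O chelate may sequester copper. The fallback uses known chemistry and sets out from 7. IBX in DMF at rt oxidises the phenol to the o-quinone 8, which is reduced in the same flask with aqueous Na2S2O4 to the catechol 3-[3,4-dihydroxy-5-(3-methylbut-2-en-1-yl)phenyl]-5-hydroxy-7-(methoxymethoxy)-4H-chromen-4-one F1. DDQ (1.1 equiv, benzene, rt → 60 °C) then closes the pyran by the classical dehydrogenative cyclisation of an o-prenylphenol; only the oxygen next to the prenyl group can ring-close. The fallback comes back to the route at 10.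

Step 7 (Claisen shift into the position flanked by the isoflavone) is the second risk. The hindered [3,3] shift competes with loss of isoprene back to 10. The fallback sets out from 10 and replaces the [3,3] shift by a [1,3] shift. Prenyl bromide and K2CO3 in acetone give the linear prenyl ether 3-{2,2-dimethyl-8-[(3-methylbut-2-en-1-yl)oxy]-2H-chromen-6-yl}-5-hydroxy-7-(methoxymethoxy)-4H-chromen-4-one F2. Montmorillonite K10 (or Florisil) in CH2Cl2 at 0 °C → rt then promotes the known clay-mediated 1,3 O→C migration of aryl prenyl ethers to the ortho carbon. The fallback comes back to the route at 13.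

Step 8 (acidic MOM removal) is the third risk. The o-prenylphenol can cyclise to a chroman, and the electron-rich chromene can add methanol. The fallback sets out from 10 and changes the protecting group so that the prenylphenol never meets acid. The MOM group is removed at this stage with 3 M HCl/MeOH to give 5,7-dihydroxy-3-(8-hydroxy-2,2-dimethyl-2H-chromen-6-yl)-4H-chromen-4-one (semilicoisoflavone B) F3. Pivaloyl chloride (1.0 equiv) and K2CO3 (1.0 equiv) in acetone at 0 °C acylate the most acidic 7-OH to give 5-hydroxy-3-(8-hydroxy-2,2-dimethyl-2H-chromen-6-yl)-4-oxo-4H-chromen-7-yl pivalate F4. Pd(PPh3)4 and carbonate 4 give the tertiary ether 3-{2,2-dimethyl-8-[(2-methylbut-3-en-2-yl)oxy]-2H-chromen-6-yl}-5-hydroxy-4-oxo-4H-chromen-7-yl pivalate F5. Heating in N,N-diethylaniline at 135 °C passes through the transient ortho-dienone 3-[2,2-dimethyl-7-(3-methylbut-2-en-1-yl)-8-oxo-7,8-dihydro-2H-chromen-6-yl]-5-hydroxy-4-oxo-4H-chromen-7-yl pivalate F6 to 5-hydroxy-3-[8-hydroxy-2,2-dimethyl-7-(3-methylbut-2-en-1-yl)-2H-chromen-6-yl]-4-oxo-4H-chromen-7-yl pivalate F7. Catalytic K2CO3 in MeOH at rt removes the pivalate and the fallback comes back to the route at 14.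

**Further compounds**
F1 | step 5 | 3-[3,4-dihydroxy-5-(3-methylbut-2-en-1-yl)phenyl]-5-hydroxy-7-(methoxymethoxy)-4H-chromen-4-one | COCOc1cc(O)c2c(c1)occ(-c1cc(O)c(O)c(CC=C(C)C)c1)c2=O
F2 | step 7 | 3-{2,2-dimethyl-8-[(3-methylbut-2-en-1-yl)oxy]-2H-chromen-6-yl}-5-hydroxy-7-(methoxymethoxy)-4H-chromen-4-one | COCOc1cc(O)c2c(c1)occ(-c1cc(OCC=C(C)C)c3OC(C)(C)C=Cc3c1)c2=O
F3 | step 8 | 5,7-dihydroxy-3-(8-hydroxy-2,2-dimethyl-2H-chromen-6-yl)-4H-chromen-4-one | Oc1cc(O)c2c(c1)occ(-c1cc(O)c3OC(C)(C)C=Cc3c1)c2=O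
F4 | step 8 | 5-hydroxy-3-(8-hydroxy-2,2-dimethyl-2H-chromen-6-yl)-4-oxo-4H-chromen-7-yl pivalate | CC(C)(C)C(=O)Oc1cc(O)c2c(c1)occ(-c1cc(O)c3OC(C)(C)C=Cc3c1)c2=O
F5 | step 8 | 3-{2,2-dimethyl-8-[(2-methylbut-3-en-2-yl)oxy]-2H-chromen-6-yl}-5-hydroxy-4-oxo-4H-chromen-7-yl pivalate | CC(C)(C)C(=O)Oc1cc(O)c2c(c1)occ(-c1cc(OC(C)(C)C=C)c3OC(C)(C)C=Cc3c1)c2=O
F6 | step 8 | 3-[2,2-dimethyl-7-(3-methylbut-2-en-1-yl)-8-oxo-7,8-dihydro-2H-chromen-6-yl]-5-hydroxy-4-oxo-4H-chromen-7-yl pivalate (racemic, transient) | CC(C)(C)C(=O)Oc1cc(O)c2c(c1)occ(C1=CC3=C(OC(C)(C)C=C3)C(=O)C1CC=C(C)C)c2=O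
F7 | step 8 | 5-hydroxy-3-[8-hydroxy-2,2-dimethyl-7-(3-methylbut-2-en-1-yl)-2H-chromen-6-yl]-4-oxo-4H-chromen-7-yl pivalate | CC(C)(C)C(=O)Oc1cc(O)c2c(c1)occ(-c1cc3C=CC(C)(C)Oc3c(O)c1CC=C(C)C)c2=O
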